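**Retrosynthetic overview**

- Isobutylshikonin ⇒ (ester, MOM and silyl adjustments) 2-substituted 5,8-bis(methoxymethoxy)-1,4-naphthoquinone ⇒ (oxidative demethylation) 4-methoxy-1-naphthol.
- Feature used: ring B (C1, C2, C3, C4, C4a, C8a) carries oxygen on C1 and C4 and the side chain on C2, beside the C1 oxygen. A para-dioxygenated benzo ring with one substituent ortho to the phenol is the pattern a chromium carbene/alkyne/CO benzannulation gives.
- Ring B is cut at C3–C4, C1–C2 and C1–C8a: an aryl(methoxy)carbene complex of zerovalent chromium (ring A, from hydroquinone), a terminal alkyne carrying the (R)-silyloxy carbinol, and one CO ligand that becomes C1.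
- Alkyne ⇒ TMS-ynone ⇒ Weinreb amide of 4-methylpent-3-enoic acid; the stereocenter comes from asymmetric transfer hydrogenation of the ynone.
- Ring order: ring A is bought with hydroquinone; ring B is formed in the benzannulation; no other ring is made.

Key step: step 8

Remark: species that exist only fleetingly within one operation (the chromium vinylcarbene and vinylketene of step 8, half-protected species in steps 1 and 12) are described but not numbered. The sense of induction in step 5 is assigned by analogy and should be checked on 14 by Mosher ester analysis.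

**Route**

Step 1
Reactants: 1 hydroquinone
Product: 2 1,4-bis(methoxymethoxy)benzene
Conditions: MOMCl, i-Pr2NEt, CH2Cl2 (DMF cosolvent), 0 °C → rt
Reagents that add atoms: chloromethyl methyl ether, COCCl
Why: Double O-alkylation of the phenols with the reactive α-chloro ether (MOM protection) installs groups that later direct ortho-lithiation and come off with mild acid.

Step 2
Reactants: 2 1,4-bis(methoxymethoxy)benzene; 3 chromium hexacarbonyl
Product: 6 pentacarbonyl{[2,5-bis(methoxymethoxy)phenyl](methoxy)methylidene}chromium, via aryllithium 4 (not isolated), via lithium acylchromate 5 (not isolated)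
Conditions: n-BuLi, THF, 0 °C → rt; Cr(CO)6, THF, 0 °C → rt; evaporate; Me3OBF4, CH2Cl2, 0 °C
Reagents that add atoms: trimethyloxonium tetrafluoroborate, C[O+](C)C.F[B-](F)(F)F
Why: MOM-directed ortho-lithiation (all four ring positions are equivalent), addition of the aryllithium to a CO ligand and O-methylation of the acylchromate with Meerwein salt is the classical Fischer carbene complex synthesis.

Step 3
Reactants: 7 4-methylpent-3-enoic acid
Product: 9 N-methoxy-N,4-dimethylpent-3-enamide, via acyl imidazole 8 (not isolated)
Conditions: CDI, CH2Cl2, rt; then MeNH(OMe)·HCl, rt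
Reagents that add atoms: N,O-dimethylhydroxylamine hydrochloride, CNOC.Cl
Why: Carbonyldiimidazole activation and aminolysis (Weinreb amide formation) run under near-neutral conditions that should not move the β,γ-double bond into conjugation.

Step 4
Reactants: 9 N-methoxy-N,4-dimethylpent-3-enamide; 10 ethynyltrimethylsilane
Product: 13 6-methyl-1-(trimethylsilyl)hept-5-en-1-yn-3-one, via lithium silylacetylide 11 (not isolated), via tetrahedral lithium adduct 12 (not isolated)
Conditions: 10, n-BuLi, THF, −78 °C; then 9, −78 → 0 °C; cold 1 M HCl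
Reagents that add atoms: none
Why: Weinreb ketone synthesis: the acetylide adds once and the chelated tetrahedral adduct survives until the acidic quench, so the ynone forms without over-addition.

Step 5
Reactants: 13 6-methyl-1-(trimethylsilyl)hept-5-en-1-yn-3-one
Product: 14 (3R)-6-methyl-1-(trimethylsilyl)hept-5-en-1-yn-3-ol
Conditions: Ru[(1R,2R)-TsNCH(Ph)CH(Ph)NH](η6-p-cymene) (1 mol %), i-PrOH, rt
Reagents that add atoms: none
Why: Noyori asymmetric transfer hydrogenation of an α,β-acetylenic ketone: the (R,R)-configured ruthenium amide passes hydride from 2-propanol through the six-membered bifunctional transition state with the alkynyl group in the place an aryl group takes, which should give the (R)-carbinol, and this fast, base-free reduction should outrun migration of the skipped double bond.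

Step 6
Reactants: 14 (3R)-6-methyl-1-(trimethylsilyl)hept-5-en-1-yn-3-ol
Product: 15 tert-butyldimethyl{[(3R)-6-methyl-1-(trimethylsilyl)hept-5-en-1-yn-3-yl]oxy}silane
Conditions: TBSCl, imidazole, DMF, rt
Reagents that add atoms: tert-butyldimethylsilyl chloride, CC(C)(C)[Si](C)(C)Cl
Why: Imidazole-promoted O-silylation of the secondary alcohol leaves the C–O bond of the stereocenter untouched and gives a non-volatile intermediate.

Step 7
Reactants: 15 tert-butyldimethyl{[(3R)-6-methyl-1-(trimethylsilyl)hept-5-en-1-yn-3-yl]oxy}silane
Product: 16 (3R)-3-(tert-butyldimethylsilyloxy)-6-methylhept-5-en-1-yne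
Conditions: K2CO3 (cat.), MeOH, rt
Reagents that add atoms: none
Why: Base-catalysed methanolysis of the alkynyl C–Si bond (protiodesilylation) is selective because the TBS ether is inert to K2CO3 in methanol.

Step 8
Reactants: 6 pentacarbonyl{[2,5-bis(methoxymethoxy)phenyl](methoxy)methylidene}chromium; 16 (3R)-3-(tert-butyldimethylsilyloxy)-6-methylhept-5-en-1-yne
Product: 18 2-[(1R)-1-(tert-butyldimethylsilyloxy)-4-methylpent-3-enyl]-4-methoxy-5,8-bis(methoxymethoxy)naphthalen-1-ol, via tricarbonylchromium naphthol complex 17 (not isolated)
Conditions: 6 (1.3 equiv), degassed THF (0.05 M), 55 °C, Ar; then air, Et2O, rt; quick filtration through silica, used at once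
Reagents that add atoms: none
Why: Dötz benzannulation: thermal loss of one cis CO from 6 (eased by the neighbouring MOM oxygen), then coordination and insertion of the alkyne into the Cr=C bond gives a vinylcarbene, CO insertion gives a chromium-bound dienylketene, and this closes onto the aryl ortho carbon and tautomerises to the naphthol, first held as its Cr(CO)3 complex 17 and released on exposure to air. The closest known reaction type is the benzannulation of aryl(alkoxy)carbene complexes of zerovalent chromium with terminal alkynes, propargylic silyl ethers included. Ring B closes by 6π-electrocyclisation of the ketene (C1–C8a) after the two insertions have made C3–C4 and C1–C2, a formal [3+2+1] assembly. No stereocenter is created, and the propargylic stereocenter keeps all four bonds under neutral, non-ionising conditions because a silyl ether is a poor leaving group. The required regioselectivity comes from the terminal alkyne, whose unsubstituted carbon bonds to the carbene carbon so that the branched carbon ends beside the CO-derived C1 (the minor regioisomer would in any case give the same quinone in step 9 because ring A is symmetric), and closure can only occur at the single free ortho position of the 2,5-dioxygenated aryl group. Phenol formation over indene or cyclobutenone products is favoured by the methoxy carbene in THF at moderate temperature, and the trisubstituted alkene cannot trap the vinylcarbene because cyclopropanation would have to build a bicyclo[2.1.0]pentane.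

Step 9
Reactants: 18 2-[(1R)-1-(tert-butyldimethylsilyloxy)-4-methylpent-3-enyl]-4-methoxy-5,8-bis(methoxymethoxy)naphthalen-1-ol
Product: 19 2-[(1R)-1-(tert-butyldimethylsilyloxy)-4-methylpent-3-enyl]-5,8-bis(methoxymethoxy)naphthalene-1,4-dione
Conditions: PhI(OAc)2 (1.1 equiv), MeCN/H2O (4:1), 0 °C
Reagents that add atoms: water, O
Why: Oxidative demethylation of a para-methoxyphenol with PhI(OAc)2 (aryloxy–iodine intermediate, water addition at C4, loss of methanol) should occur only in ring B, whose free phenol is far easier to oxidise than the bis-acetal ring A, and the mild medium spares the MOM and TBS groups and the alkene.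

Step 10
Reactants: 19 2-[(1R)-1-(tert-butyldimethylsilyloxy)-4-methylpent-3-enyl]-5,8-bis(methoxymethoxy)naphthalene-1,4-dione
Product: 20 2-[(1R)-1-hydroxy-4-methylpent-3-enyl]-5,8-bis(methoxymethoxy)naphthalene-1,4-dione
Conditions: HF·pyridine, pyridine, THF, 0 °C → rt
Reagents that add atoms: none
Why: Fluoride-driven Si–O cleavage with buffered HF·pyridine avoids the basic Bu4NF conditions that degrade quinones and should leave the aryl MOM ethers intact.

Step 11
Reactants: 20 2-[(1R)-1-hydroxy-4-methylpent-3-enyl]-5,8-bis(methoxymethoxy)naphthalene-1,4-dione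
Product: 21 (1R)-1-[5,8-bis(methoxymethoxy)-1,4-dioxo-1,4-dihydronaphthalen-2-yl]-4-methylpent-3-enyl 2-methylpropanoate
Conditions: (i-PrCO)2O, DMAP (cat.), pyridine, CH2Cl2, 0 °C → rt
Reagents that add atoms: isobutyric anhydride, CC(C)C(=O)OC(=O)C(C)C
Why: DMAP-catalysed acylation of the only free hydroxy group uses bases too weak to deprotonate the position γ to the quinone carbonyl, so the configuration should be retained.

Step 12
Reactants: 21 (1R)-1-[5,8-bis(methoxymethoxy)-1,4-dioxo-1,4-dihydronaphthalen-2-yl]-4-methylpent-3-enyl 2-methylpropanoate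
Product: 22 isobutylshikonin, (1R)-1-(5,8-dihydroxy-1,4-dioxo-1,4-dihydronaphthalen-2-yl)-4-methylpent-3-enyl 2-methylpropanoate
Conditions: HCl (1 M in MeOH), CH2Cl2, 0 °C → rt
Reagents that add atoms: none
Why: Acid-catalysed acetal exchange removes the two MOM ethers, which are activated because the aryl oxygens peri to the quinone carbonyls are good leaving groups, while the ester on a carbon attached to the electron-poor quinone should not ionise and the alkene is not protonated by dilute HCl at or below room temperature.

**Compound list**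

1 | hydroquinone | Oc1ccc(O)cc1 | starting material
2 | 1,4-bis(methoxymethoxy)benzene | COCOc1ccc(OCOC)cc1 | intermediate
3 | chromium hexacarbonyl, Cr(CO)6 | O=C=[Cr](=C=O)(=C=O)(=C=O)(=C=O)=C=O | starting material
4 | [2,5-bis(methoxymethoxy)phenyl]lithium | [Li]c1cc(OCOC)ccc1OCOC | intermediate (not isolated)
5 | lithium pentacarbonyl[2,5-bis(methoxymethoxy)benzoyl]chromate | [Li+].[O-]C(=[Cr](=C=O)(=C=O)(=C=O)(=C=O)=C=O)c1cc(OCOC)ccc1OCOC | intermediate (not isolated)
6 | pentacarbonyl{[2,5-bis(methoxymethoxy)phenyl](methoxy)methylidene}chromium | COC(=[Cr](=C=O)(=C=O)(=C=O)(=C=O)=C=O)c1cc(OCOC)ccc1OCOC | intermediate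
7 | 4-methylpent-3-enoic acid | CC(C)=CCC(=O)O | starting material
8 | 1-(4-methylpent-3-enoyl)imidazole | CC(C)=CCC(=O)n1ccnc1 | intermediate (not isolated)
9 | N-methoxy-N,4-dimethylpent-3-enamide | CC(C)=CCC(=O)N(C)OC | intermediate
10 | ethynyltrimethylsilane | C#C[Si](C)(C)C | starting material
11 | lithium (trimethylsilyl)acetylide | [Li]C#C[Si](C)(C)C | intermediate (not isolated)
12 | lithium 3-[methoxy(methyl)amino]-6-methyl-1-(trimethylsilyl)hept-5-en-1-yn-3-olate | CC(C)=CCC(O[Li])(C#C[Si](C)(C)C)N(C)OC | intermediate (not isolated)
13 | 6-methyl-1-(trimethylsilyl)hept-5-en-1-yn-3-one | CC(C)=CCC(=O)C#C[Si](C)(C)C | intermediate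
14 | (3R)-6-methyl-1-(trimethylsilyl)hept-5-en-1-yn-3-ol | CC(C)=CC[C@@H](O)C#C[Si](C)(C)C | intermediate
15 | tert-butyldimethyl{[(3R)-6-methyl-1-(trimethylsilyl)hept-5-en-1-yn-3-yl]oxy}silane | CC(C)=CC[C@@H](O[Si](C)(C)C(C)(C)C)C#C[Si](C)(C)C | intermediate
16 | (3R)-3-(tert-butyldimethylsilyloxy)-6-methylhept-5-en-1-yne | CC(C)=CC[C@@H](O[Si](C)(C)C(C)(C)C)C#C | intermediate
17 | tricarbonyl(η6-naphthol)chromium complex of 18, Cr(CO)3 bound to ring B (drawn as arene and Cr(CO)3 fragment side by side) | CC(C)=CC[C@@H](O[Si](C)(C)C(C)(C)C)c1cc(OC)c2c(OCOC)ccc(OCOC)c2c1O.O=C=[Cr](=C=O)=C=O | intermediate (not isolated)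
18 | 2-[(1R)-1-(tert-butyldimethylsilyloxy)-4-methylpent-3-enyl]-4-methoxy-5,8-bis(methoxymethoxy)naphthalen-1-ol | CC(C)=CC[C@@H](O[Si](C)(C)C(C)(C)C)c1cc(OC)c2c(OCOC)ccc(OCOC)c2c1O | intermediate
19 | 2-[(1R)-1-(tert-butyldimethylsilyloxy)-4-methylpent-3-enyl]-5,8-bis(methoxymethoxy)naphthalene-1,4-dione | CC(C)=CC[C@@H](O[Si](C)(C)C(C)(C)C)C1=CC(=O)c2c(OCOC)ccc(OCOC)c2C1=O | intermediate
20 | 2-[(1R)-1-hydroxy-4-methylpent-3-enyl]-5,8-bis(methoxymethoxy)naphthalene-1,4-dione | CC(C)=CC[C@@H](O)C1=CC(=O)c2c(OCOC)ccc(OCOC)c2C1=O | intermediate
21 | (1R)-1-[5,8-bis(methoxymethoxy)-1,4-dioxo-1,4-dihydronaphthalen-2-yl]-4-methylpent-3-enyl 2-methylpropanoate | CC(C)=CC[C@@H](OC(=O)C(C)C)C1=CC(=O)c2c(OCOC)ccc(OCOC)c2C1=O | intermediate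
22 | isobutylshikonin, (1R)-1-(5,8-dihydroxy-1,4-dioxo-1,4-dihydronaphthalen-2-yl)-4-methylpent-3-enyl 2-methylpropanoate | CC(C)=CC[C@@H](OC(=O)C(C)C)C1=CC(=O)c2c(O)ccc(O)c2C1=O | target

**Step count and risks**

Total: 12 steps. Longest linear sequence: 10 steps (steps 3–7, then 8–12, from 4-methylpent-3-enoic acid); the carbene arm is 2 steps before the union.

Steps most likely to fail:

1. Step 8 (benzannulation). After CO loss the ortho MOM oxygen may bind chromium and hold back alkyne uptake. The vinylcarbene may also cyclise without CO insertion (indene, furan or cyclobutenone channels), and the electron-rich naphthol may be lost to uncontrolled air oxidation during release from chromium. Fallback: a polar route with a preformed naphthalene, the side chain as acyl electrophile and the stereocenter set by ketone reduction. It sets out from Weinreb amide 9 and comes back at 21.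
   - Purchased naphthazarin F1 would be reduced with Na2S2O4 and the tetrol alkylated with NaH/MOMCl in DMF to 1,4,5,8-tetrakis(methoxymethoxy)naphthalene F2.
   - MOM-directed lithiation of F2 with n-BuLi/TMEDA in THF (all four free positions are equivalent) and acylation with 9 at −78 °C would give the 2-naphthyl ketone F3.
   - Reduction with (+)-Ipc2BCl in THF at −25 °C, the aryl group acting as the large substituent, should give the (R)-carbinol F4.
   - Isobutyric anhydride/DMAP/pyridine would give the isobutyrate F5.
   - Oxidation with (NH4)2Ce(NO3)6 in MeCN/H2O at 0 °C would give 21 together with the ring-A quinone isomer F6. Step 12 converts both into 22, because the two dihydroxyquinone forms are tautomers of one compound.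

2. Step 12 (MOM removal). Acid strong enough to cleave both aryl acetals may also solvolyse or transesterify the isobutyrate or add to the trisubstituted alkene. Fallback: change the order, unmasking first and acylating last. It sets out from 20 and comes back at 22. Treatment of 20 with HCl in MeOH/CH2Cl2 would give shikonin F7. Its side-chain hydroxy group would then be esterified selectively with isobutyric acid, DCC and DMAP in CH2Cl2 at 0 °C, since the two phenols are hydrogen-bonded to the quinone carbonyls and are poor nucleophiles.

3. Step 10 (desilylation on the quinone). Si–O cleavage at the hindered carbinol beside the quinone may be slow, so that prolonged exposure strips MOM groups or degrades the quinone. Fallback: desilylate before the quinone exists. It sets out from naphthol 18 and comes back at 20. Bu4NF buffered with AcOH in THF would remove the TBS group of 18 to give the desilylated naphthol F8, which PhI(OAc)2 in MeCN/H2O at 0 °C would oxidise directly to 20.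

**Further compounds**

F1 | step 8 | 5,8-dihydroxynaphthalene-1,4-dione (naphthazarin) | O=C1C=CC(=O)c2c(O)ccc(O)c12
F2 | step 8 | 1,4,5,8-tetrakis(methoxymethoxy)naphthalene | COCOc1ccc(OCOC)c2c(OCOC)ccc(OCOC)c12
F3 | step 8 | 4-methyl-1-[1,4,5,8-tetrakis(methoxymethoxy)naphthalen-2-yl]pent-3-en-1-one | CC(C)=CCC(=O)c1cc(OCOC)c2c(OCOC)ccc(OCOC)c2c1OCOC
F4 | step 8 | (1R)-4-methyl-1-[1,4,5,8-tetrakis(methoxymethoxy)naphthalen-2-yl]pent-3-en-1-ol | CC(C)=CC[C@@H](O)c1cc(OCOC)c2c(OCOC)ccc(OCOC)c2c1OCOC
F5 | step 8 | (1R)-4-methyl-1-[1,4,5,8-tetrakis(methoxymethoxy)naphthalen-2-yl]pent-3-enyl 2-methylpropanoate | CC(C)=CC[C@@H](OC(=O)C(C)C)c1cc(OCOC)c2c(OCOC)ccc(OCOC)c2c1OCOC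
F6 | step 8 | (1R)-1-[1,4-bis(methoxymethoxy)-5,8-dioxo-5,8-dihydronaphthalen-2-yl]-4-methylpent-3-enyl 2-methylpropanoate | CC(C)=CC[C@@H](OC(=O)C(C)C)c1cc(OCOC)c2C(=O)C=CC(=O)c2c1OCOC
F7 | step 12 | shikonin, 5,8-dihydroxy-2-[(1R)-1-hydroxy-4-methylpent-3-enyl]naphthalene-1,4-dione | CC(C)=CC[C@@H](O)C1=CC(=O)c2c(O)ccc(O)c2C1=O
F8 | step 10 | 2-[(1R)-1-hydroxy-4-methylpent-3-enyl]-4-methoxy-5,8-bis(methoxymethoxy)naphthalen-1-ol | CC(C)=CC[C@@H](O)c1cc(OC)c2c(OCOC)ccc(OCOC)c2c1O
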